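I read both flasks at 6.0 min, later than the last larch reading at 4.00 min, and in the larch run free monomer reads 11.8% at 3.00 min and 12.2% at 4.00 min, a step of 0.4 percentage points against a scatter of 0.5 points, so I take it that I am asked for an end state and not for a rate.

| setting | larch | ash | winter | spring |
|---|---|---|---|---|
| free monomer | 0.50 mM | 0.50 mM | 0.50 mM | 0.50 mM |
| initiator | 1.5 mol% | 2.4 mol% | 2.2 mol% | 1.2 mol% |
| remark | run made earlier | run made earlier |  |  |
| time |  |  | 6.0 min | 6.0 min |

- larch (time / min: monomer in chains / %, free monomer / %): 0.667: 68.8, 30.7; 1.33: 83.2, 16.2; 2.00: 84.0, 13.4; 2.50: 85.8, 12.2; 3.00: 86.2, 11.8; 4.00: 86.6, 12.2
- ash (time / min: monomer in chains / %, free monomer / %): 0.333: 55.9, 43.8; 0.500: 73.0, 26.6; 0.833: 84.4, 13.9; 1.33: 90.0, 7.2; 2.00: 91.3, 5.8; 3.00: 92.3, 5.1; 4.00: 91.6, 5.6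

(standard deviation of a reading: 0.5 percentage points)

- the average divides the monomer in chains by the number of chains begun, living and dead together
- the earlier runs do not show the number of chains; that part of a forecast is a guess

- which of the two ends with the longer chains by the average number of monomer units in a chain (chains begun, living or dead) ("neither" if they lie within 10%) (winter / spring / neither)
- average number of monomer units in a chain (chains begun, living or dead) at the end, winter
- average number of monomer units in a chain (chains begun, living or dead) at the end, spring

The length at the end is the share of the charge standing in chains divided by the chains begun per free monomer charged, and since the earlier runs do not show the chains, I guess one chain per initiator. My first round puts the whole charge into chains, which gives 83.3 for spring and 45.5 for winter; I call this the charge ratio, free monomer charged per initiator charged.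

Then I put the answer back in, because the runs stop short. The logarithm of charge over what is left reads 2.10 in the larch run and 2.88 in the ash run, which goes as the loading to the power 0.670, so I expect 6.59% free monomer in winter and 16.3% in spring. The larch and ash readings fall short of the charge by 1.2 points and 2.8 points, near their loadings, so I also take off each loading, leaving 91.2% in chains in winter and 82.5% in spring. That gives me 41.5 for winter and 68.7 for spring. The charge ratios differ by a factor of 1.83, more than the factor of 1.11 between the shares, so one number was enough for the order but not for the lengths.

The forecast says spring, with 41 for winter and 69 for spring, on the ground “The guess is one chain begun per initiator”.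

The flasks give spring as the longer, with 43.8 units in winter and 71.4 in spring, which is 85.7% of the spring charge ratio.

    free monomer + initiator → living end + monomer in chains (k = 220 M⁻¹ s⁻¹)
    free monomer + living end → monomer in chains + living end, rate k2*[living end]*[free monomer] (k = 6600 M⁻¹ s⁻¹)
    living end + monomer in chains → dead end A (k = 78.0 M⁻¹ s⁻¹)
    initiator → spent initiator B (k = 0.00280 s⁻¹)

In spring, half of the turnover of free monomer and initiator into living end is done by 0.104 min, far sooner than the 4.1 min half-life of initiator by its loss to spent initiator B alone. Spent initiator B holds 3.25% of the spring initiator charge at the end, and 0% of that charge is left as initiator. A neighbour of spring charged with 3 mol% has a charge ratio of 33.3 and holds 93.9% in chains, which reckons to 31.3 units against the 34.1 it gives, and at its end spent initiator B holds 7.03% of its initiator charge and 1.1% is left as initiator.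

The earlier runs and the new flask were generated by integration with constants of no real substance; scatter was added.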